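**Retrosynthetic overview**
- The target 11 is an achiral isoflavone. The strategy rests on the C3–C4 bond of its 4H-pyran-4-one ring (O1–C2–C3–C4–C4a–C8a): C4 (the ring C=O) is traced back to an aldehyde carbon and C3 (the carbon bearing the 4-methoxyphenyl group) to an aryl ketone carbon.
- C2=C3 comes from dehydration of the 3-aryl-3-hydroxychroman-4-one 9 (last step).
- C3–C4 comes from a carbene-catalysed intramolecular crossed benzoin reaction of keto-aldehyde 7. This closes the pyranone ring, the only ring that is made; both benzene rings are bought.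
- O1–C2 comes from O-phenacylation of salicylaldehyde 5 with bromoketone 6. 5 comes from 4-O-prenylation of 3, and 3 from Vilsmeier formylation of the symmetric 2-methoxyresorcinol 1, so the 8-methoxy group is in place from the start and only one hydroxyl has to be told from the other.

Key step: step 4

Remark on the chemistry: the target has no stereocentre and no stereogenic double bond (the prenyl alkene carries two identical methyl groups), so it is one achiral compound and no enantiocontrol is needed. The carbinol centre made in step 4 is racemic and is removed in step 5.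

**Step 1**
Reactants: 1 2-methoxyresorcinol (2-methoxybenzene-1,3-diol)
Product: 3 2,4-dihydroxy-3-methoxybenzaldehyde, via aryl iminium salt 2 (not isolated)
Conditions: POCl3 (1.2 equiv), DMF (1.5 equiv), MeCN, −15 °C → rt; then H2O, 50 °C
Reagents that add atoms: N,N-dimethylformamide CN(C)C=O; water O
Why: Vilsmeier–Haack formylation, in which the chloroiminium electrophile should attack the only doubly activated ring position (ortho to one hydroxyl and para to the other, C4 and C6 being equivalent by symmetry) and hydrolysis of the iminium salt gives the aldehyde, whose formyl group deactivates the ring against a second formylation.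

**Step 2**
Reactants: 3 2,4-dihydroxy-3-methoxybenzaldehyde; 4 prenyl bromide (1-bromo-3-methylbut-2-ene)
Product: 5 2-hydroxy-3-methoxy-4-[(3-methylbut-2-en-1-yl)oxy]benzaldehyde
Conditions: 4 (1.05 equiv), KHCO3 (1.5 equiv), DMF, rt → 40 °C
Reagents that add atoms: none
Why: Williamson etherification under bicarbonate, in which only the 4-hydroxyl (para to the formyl group, the more acidic one and not tied up in the hydrogen bond to C=O) should be deprotonated and alkylated at the primary carbon of the allylic bromide, while the chelated 2-hydroxyl is spared.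

**Step 3**
Reactants: 5 2-hydroxy-3-methoxy-4-[(3-methylbut-2-en-1-yl)oxy]benzaldehyde; 6 2-bromo-1-(4-methoxyphenyl)ethan-1-one (2-bromo-4'-methoxyacetophenone)
Product: 7 3-methoxy-2-[2-(4-methoxyphenyl)-2-oxoethoxy]-4-[(3-methylbut-2-en-1-yl)oxy]benzaldehyde
Conditions: 6 (1.05 equiv), K2CO3 (1.2 equiv), DMF, 0 °C → rt, no heating
Reagents that add atoms: none
Why: Williamson etherification of the remaining chelated phenol with a highly SN2-reactive α-bromo ketone, for which carbonate at room temperature should suffice, so that the phenacyl methylene of the product is not driven into aldol condensation with the aldehyde (Rap–Stoermer benzofuran formation).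

**Step 4**
Reactants: 7 3-methoxy-2-[2-(4-methoxyphenyl)-2-oxoethoxy]-4-[(3-methylbut-2-en-1-yl)oxy]benzaldehyde
Product: 9 rac-3-hydroxy-8-methoxy-3-(4-methoxyphenyl)-7-[(3-methylbut-2-en-1-yl)oxy]-2,3-dihydro-4H-chromen-4-one, via Breslow enaminol 8 (not isolated)
Conditions: 2-(pentafluorophenyl)-6,7-dihydro-5H-pyrrolo[2,1-c][1,2,4]triazol-2-ium tetrafluoroborate (10 mol%), Et3N (10 mol%), degassed PhMe (0.05 M), rt, Ar
Reagents that add atoms: none
Why: The triazolylidene freed by Et3N adds to the formyl carbon, and proton transfer gives the Breslow enaminol 8, an acyl-anion equivalent at the future C4. Its nucleophilic carbon attacks the tethered p-anisyl ketone (the future C3) in a 6-exo-trig closure that forms the C3–C4 bond and the dihydropyranone ring, and collapse of the adduct releases the carbene and the α-hydroxy ketone. This is the known carbene-catalysed intramolecular crossed aldehyde–ketone benzoin reaction of 2-(phenacyloxy)benzaldehydes, which gives 3-aryl-3-hydroxychroman-4-ones. The new carbinol centre C3 is formed racemic because catalyst and substrate are achiral, and no control is needed since it becomes sp2 in step 5. The selectivity required is carbene addition to the aldehyde in preference to enolisation of the phenacyl methylene (aldol condensation to a 2-aroylbenzofuran) and to intermolecular benzoin coupling: only the aldehyde can form a Breslow intermediate, the ketone is held where a six-membered ring closes quickly, and the base is a weak amine in catalytic amount at high dilution. The prenyl ether, the aryl ethers and the ketol product should be inert under these conditions as long as air is excluded.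

**Step 5**
Reactants: 9 rac-3-hydroxy-8-methoxy-3-(4-methoxyphenyl)-7-[(3-methylbut-2-en-1-yl)oxy]-2,3-dihydro-4H-chromen-4-one
Product: 11 8-methoxy-3-(4-methoxyphenyl)-7-[(3-methylbut-2-en-1-yl)oxy]-4H-chromen-4-one, via tertiary sulfamate salt 10 (not isolated)
Conditions: Burgess reagent (methyl N-(triethylammoniosulfonyl)carbamate, 2 equiv), PhMe, rt → 60 °C
Reagents that add atoms: none
Why: Burgess dehydration, in which the tertiary alcohol is converted into its sulfamate and this should undergo thermal syn-elimination (Ei) with the cis hydrogen at C2, the only β-hydrogen present, helped by the p-anisyl group at C3 and by formation of the conjugated 4-pyranone, under neutral conditions that leave the prenyl and aryl ethers untouched.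

**Compound list**
1 | 2-methoxyresorcinol (2-methoxybenzene-1,3-diol) | COc1c(O)cccc1O | starting material
2 | [(2,4-dihydroxy-3-methoxyphenyl)methylidene]dimethylammonium dichlorophosphate (not isolated) | C[N+](C)=Cc1ccc(O)c(OC)c1O.[O-]P(=O)(Cl)Cl | intermediate
3 | 2,4-dihydroxy-3-methoxybenzaldehyde | COc1c(O)ccc(C=O)c1O | intermediate
4 | prenyl bromide (1-bromo-3-methylbut-2-ene) | CC(C)=CCBr | starting material
5 | 2-hydroxy-3-methoxy-4-[(3-methylbut-2-en-1-yl)oxy]benzaldehyde | COc1c(OCC=C(C)C)ccc(C=O)c1O | intermediate
6 | 2-bromo-1-(4-methoxyphenyl)ethan-1-one | COc1ccc(C(=O)CBr)cc1 | starting material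
7 | 3-methoxy-2-[2-(4-methoxyphenyl)-2-oxoethoxy]-4-[(3-methylbut-2-en-1-yl)oxy]benzaldehyde | COc1ccc(C(=O)COc2c(C=O)ccc(OCC=C(C)C)c2OC)cc1 | intermediate
8 | Breslow enaminol of 7, catalyst-bound: 3-(hydroxy{3-methoxy-2-[2-(4-methoxyphenyl)-2-oxoethoxy]-4-[(3-methylbut-2-en-1-yl)oxy]phenyl}methylidene)-2-(pentafluorophenyl)-2,5,6,7-tetrahydro-3H-pyrrolo[2,1-c][1,2,4]triazole (alkene geometry not defined, not isolated) | OC(=C1N(c2c(F)c(F)c(F)c(F)c2F)N=C2CCCN12)c1ccc(OCC=C(C)C)c(OC)c1OCC(=O)c1ccc(OC)cc1 | intermediate
9 | rac-3-hydroxy-8-methoxy-3-(4-methoxyphenyl)-7-[(3-methylbut-2-en-1-yl)oxy]-2,3-dihydro-4H-chromen-4-one (racemate) | COc1ccc(C2(O)COc3c(OC)c(OCC=C(C)C)ccc3C2=O)cc1 | intermediate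
10 | triethylammonium salt of the N-(methoxycarbonyl)sulfamate ester of 9 (racemate, not isolated) | COc1ccc(C2(OS(=O)(=O)[N-]C(=O)OC)COc3c(OC)c(OCC=C(C)C)ccc3C2=O)cc1.CC[NH+](CC)CC | intermediate
11 | 8-methoxy-3-(4-methoxyphenyl)-7-[(3-methylbut-2-en-1-yl)oxy]-4H-chromen-4-one (achiral) | COc1ccc(-c2coc3c(OC)c(OCC=C(C)C)ccc3c2=O)cc1 | target

**Total step count:** 5
**Longest linear sequence:** 5 steps (1 → 3 → 5 → 7 → 9 → 11; 4 and 6 are bought)

**Steps most likely to fail**

Step 4. The Breslow adduct may form slowly at the electron-rich aldehyde, which is flanked by an ortho alkoxy group. Base-induced enolisation of the phenacyl methylene with aldol condensation onto the aldehyde, or oxidation of the acyl-anion equivalent by traces of air, could then take over. The fallback builds the pyranone by the deoxybenzoin route. It sets out from 5 and returns to the route at 11.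
- Addition of 4-methoxybenzylmagnesium chloride (2.5 equiv, THF, 0 °C; the first equivalent is consumed by the phenol) should give racemic 2-[1-hydroxy-2-(4-methoxyphenyl)ethyl]-6-methoxy-5-[(3-methylbut-2-en-1-yl)oxy]phenol F1.
- Oxidation of the benzylic alcohol with activated MnO2 in CH2Cl2 should give 1-{2-hydroxy-3-methoxy-4-[(3-methylbut-2-en-1-yl)oxy]phenyl}-2-(4-methoxyphenyl)ethan-1-one F2.
- Heating with N,N-dimethylformamide dimethyl acetal in toluene at 90 °C should give the enaminone 3-(dimethylamino)-1-{2-hydroxy-3-methoxy-4-[(3-methylbut-2-en-1-yl)oxy]phenyl}-2-(4-methoxyphenyl)prop-2-en-1-one F3, which closes onto the phenol with loss of dimethylamine to give 11.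

Step 5. Ionisation of the sulfamate next to the carbonyl may be sluggish, so that elimination stays incomplete, or the α-ketol undergoes a 1,2-shift or substitution instead of losing the C2 hydrogen. The fallback replaces dehydration by deoxygenation followed by dehydrogenation. It sets out from 9 and returns at 11.
- SmI2 (2.2 equiv, THF–MeOH, −78 °C) should cleave the α-hydroxyl reductively to give rac-8-methoxy-3-(4-methoxyphenyl)-7-[(3-methylbut-2-en-1-yl)oxy]-2,3-dihydro-4H-chromen-4-one F4.
- Its enolate (LiHMDS, THF, −78 °C) should be selenenylated with PhSeCl to rac-8-methoxy-3-(4-methoxyphenyl)-7-[(3-methylbut-2-en-1-yl)oxy]-3-(phenylselanyl)-2,3-dihydro-4H-chromen-4-one F5.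
- Oxidation with NaIO4 in aqueous THF–MeOH at 0 °C → rt should give the selenoxide 3-(benzeneseleninyl)-8-methoxy-3-(4-methoxyphenyl)-7-[(3-methylbut-2-en-1-yl)oxy]-2,3-dihydro-4H-chromen-4-one F6, which should undergo syn-elimination towards C2, the only side with a hydrogen, to give 11. Periodate is chosen so that the prenyl alkene is not epoxidised.

Step 3. The hindered, hydrogen-bonded phenol may alkylate slowly, and the ether once formed may be deprotonated at its methylene by carbonate and cyclise onto the aldehyde, so the product could be consumed as it forms. The fallback forms the same ether without base. It sets out from 5 and returns at 7: Mitsunobu etherification of 5 with 2-hydroxy-1-(4-methoxyphenyl)ethan-1-one (PPh3, DIAD, THF, 0 °C → rt), in which the acidic salicylaldehyde hydroxyl is the pronucleophile and no enolate of the product can arise. No new intermediate is made.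

**Further compounds**
F1 | step 4 | 2-[1-hydroxy-2-(4-methoxyphenyl)ethyl]-6-methoxy-5-[(3-methylbut-2-en-1-yl)oxy]phenol (racemate) | COc1ccc(CC(O)c2ccc(OCC=C(C)C)c(OC)c2O)cc1
F2 | step 4 | 1-{2-hydroxy-3-methoxy-4-[(3-methylbut-2-en-1-yl)oxy]phenyl}-2-(4-methoxyphenyl)ethan-1-one | COc1ccc(CC(=O)c2ccc(OCC=C(C)C)c(OC)c2O)cc1
F3 | step 4 | 3-(dimethylamino)-1-{2-hydroxy-3-methoxy-4-[(3-methylbut-2-en-1-yl)oxy]phenyl}-2-(4-methoxyphenyl)prop-2-en-1-one (alkene geometry not defined) | COc1ccc(C(=CN(C)C)C(=O)c2ccc(OCC=C(C)C)c(OC)c2O)cc1
F4 | step 5 | rac-8-methoxy-3-(4-methoxyphenyl)-7-[(3-methylbut-2-en-1-yl)oxy]-2,3-dihydro-4H-chromen-4-one | COc1ccc(C2COc3c(OC)c(OCC=C(C)C)ccc3C2=O)cc1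
F5 | step 5 | rac-8-methoxy-3-(4-methoxyphenyl)-7-[(3-methylbut-2-en-1-yl)oxy]-3-(phenylselanyl)-2,3-dihydro-4H-chromen-4-one | COc1ccc(C2([Se]c3ccccc3)COc3c(OC)c(OCC=C(C)C)ccc3C2=O)cc1
F6 | step 5 | 3-(benzeneseleninyl)-8-methoxy-3-(4-methoxyphenyl)-7-[(3-methylbut-2-en-1-yl)oxy]-2,3-dihydro-4H-chromen-4-one (mixture of diastereomers) | COc1ccc(C2([Se](=O)c3ccccc3)COc3c(OC)c(OCC=C(C)C)ccc3C2=O)cc1
F0 | step 3 | none | none
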